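**Plan**

- Retrosynthesis: both indole N-tosyl groups come off last. The imidazole is then cut at C4–C5, next at N1–C5 (a formamidine carbon from DMF dimethyl acetal), and finally at C2–N3 (an amidine from a nitrile and a primary amine).
- Enabling feature: imidazole C4 carries an indol-3-yl group and C5 is a bare CH. C4 can therefore begin as an acidic indol-3-ylmethyl CH2, and C5 as a formamidine carbon with NMe2 as leaving group.
- Forward: 6-bromoindole-3-carbonitrile is tosylated and part of it reduced to the aminomethylindole. Amine and nitrile are joined to the amidine, the amidine is aminomethylenated, and base closes the imidazole, the only ring built. Detosylation finishes the route.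
- Stereochemistry: the target has no stereocentre. The two sp3 centres that appear during ring closure are erased on aromatisation.

Key step: step 5

Remark: Ts = p-toluenesulfonyl. The C=N geometries of the amidine and formamidine units interconvert readily and are left unspecified; amidine 5 is drawn as one tautomer.

**Route**

Step 1
Reactants: 1 6-bromo-1H-indole-3-carbonitrile
Product: 2 6-bromo-1-tosylindole-3-carbonitrile
Conditions: TsCl, 50% aq. NaOH, Bu4NHSO4 (cat.), CH2Cl2, 0 °C → rt
Reagents that add atoms: p-toluenesulfonyl chloride, Cc1ccc(cc1)S(=O)(=O)Cl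
Why: Phase-transfer N-sulfonylation of an indole, in which the 3-cyano group makes the N–H acidic enough for interfacial deprotonation and the ion pair is tosylated at nitrogen faster than nitrile or TsCl is hydrolysed.

Step 2
Reactants: 2 6-bromo-1-tosylindole-3-carbonitrile
Product: 3 (6-bromo-1-tosylindol-3-yl)methanamine
Conditions: BH3·THF, THF, 0 °C → reflux; MeOH, then HCl/MeOH, reflux; 1 M aq. NaOH, 0 °C (free base)
Reagents that add atoms: none
Why: Borane reduction of a nitrile to the primary amine, in which the electrophilic hydride source should spare the aryl bromide and the sulfonamide, acidic methanolysis breaks the boron–nitrogen adducts, and the N-sulfonyl group prevents gramine-type loss of the new amino group.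

Step 3
Reactants: 3 (6-bromo-1-tosylindol-3-yl)methanamine, 2 6-bromo-1-tosylindole-3-carbonitrile
Product: 5 6-bromo-N-[(6-bromo-1-tosylindol-3-yl)methyl]-1-tosylindole-3-carboximidamide, via dimethylaluminium amide 4 (not isolated)
Conditions: 3, AlMe3, toluene, 0 °C → rt; then 2, 80 °C; aq. KNaC4H4O6 work-up
Reagents that add atoms: none
Why: AlMe3 turns the primary amine into the aluminium amide 4, whose Al–N bond adds across the aluminium-activated nitrile of 2 (Garigipati-type amidine synthesis), a reaction that tolerates aryl bromides and is expected to leave the weakly electrophilic indole sulfonamides alone.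

Step 4
Reactants: 5 6-bromo-N-[(6-bromo-1-tosylindol-3-yl)methyl]-1-tosylindole-3-carboximidamide, 6 N,N-dimethylformamide dimethyl acetal
Product: 7 N'-[(6-bromo-1-tosylindol-3-yl)methyl]-N-[(dimethylamino)methylidene]-6-bromo-1-tosylindole-3-carboximidamide
Conditions: 6 (3 equiv), toluene, 60 °C; evaporation with toluene, used crude
Reagents that add atoms: none
Why: Only the unsubstituted amidine nitrogen can lose two hydrogens, so condensation with the amide acetal (aminomethylenation to a formamidine) should place the Me2N–CH= unit there and leave the indolylmethyl group on the other nitrogen, with removal of methanol driving the reaction.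

Step 5
Reactants: 7 N'-[(6-bromo-1-tosylindol-3-yl)methyl]-N-[(dimethylamino)methylidene]-6-bromo-1-tosylindole-3-carboximidamide
Product: 12 2,4-bis(6-bromo-1-tosylindol-3-yl)-1H-imidazole, via potassium diazapentadienide 8 (not isolated), via potassium aminal amidinate 9 (not isolated), via 4H-imidazole 10 (not isolated), via potassium imidazolide 11 (not isolated)
Conditions: KN(SiMe3)2 (2.2 equiv), THF, −78 °C → rt; aq. NH4Cl
Reagents that add atoms: none
Why: Proposed new method: the silazide reversibly removes a proton from the CH2 of 7, which lies between the N-sulfonylindole and an imine-type nitrogen, to give anion 8, a five-centre six-electron C–N–C–N–C system whose thermal disrotatory 1,5-electrocyclisation joins the carbanionic carbon to the formamidine carbon (imidazole C4–C5) and gives amidinate 9 without a polar 5-endo-trig addition. The ring nitrogen anion of 9 then expels dimethylamide to give the 4H-imidazole 10, whose C4–H is removed at once by that amide to give the aromatic imidazolide 11, protonated on work-up to 12; this aromatisation makes the sequence irreversible. The closest known reaction types are the base-induced 1,5-electrocyclisation of 2,4-diazapentadienyl anions to imidazolines (hydrobenzamide to amarine) and the closure of S-alkylated N-thioacylformamidines to thiazoles with loss of dimethylamine; a methylene activated only by an aryl group, closing onto a formamidine terminus, has not been shown. The one ring formed, the imidazole, closes by six-electron disrotatory electrocyclisation of the U-shaped anion, and the two sp3 centres of 9 are transient and vanish on aromatisation, so no stereocentre results. The step needs deprotonation at the indolylmethyl carbon and not at indole C2–H or the tolyl methyl: KN(SiMe3)2 is too weak to metalate C2–H appreciably and equilibrates, only the methylene anion is conjugated with the diazadiene, and the tosyl groups both acidify the CH2 and block fragmentation to a 3-methyleneindolenine.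

Step 6
Reactants: 12 2,4-bis(6-bromo-1-tosylindol-3-yl)-1H-imidazole
Product: 13 nortopsentin A
Conditions: 2 M aq. NaOH, MeOH/THF, 60 °C
Reagents that add atoms: none
Why: Hydroxide attacks sulfur of the two N-sulfonylindoles and releases the indolide leaving groups (nucleophilic N-desulfonylation), while the aryl bromides and the imidazole are inert to aqueous base and the excess base consumes any methyl tosylate before it can alkylate nitrogen.

**Compound list**

1 | 6-bromo-1H-indole-3-carbonitrile | N#Cc1c[nH]c2cc(Br)ccc12 | starting material
2 | 6-bromo-1-tosylindole-3-carbonitrile | N#Cc1cn(S(=O)(=O)c2ccc(C)cc2)c2cc(Br)ccc12 | intermediate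
3 | (6-bromo-1-tosylindol-3-yl)methanamine | NCc1cn(S(=O)(=O)c2ccc(C)cc2)c2cc(Br)ccc12 | intermediate
4 | dimethylaluminium amide of 3, drawn as monomer | C[Al](C)NCc1cn(S(=O)(=O)c2ccc(C)cc2)c2cc(Br)ccc12 | intermediate (not isolated)
5 | 6-bromo-N-[(6-bromo-1-tosylindol-3-yl)methyl]-1-tosylindole-3-carboximidamide | N=C(NCc1cn(S(=O)(=O)c2ccc(C)cc2)c2cc(Br)ccc12)c1cn(S(=O)(=O)c2ccc(C)cc2)c2cc(Br)ccc12 | intermediate
6 | N,N-dimethylformamide dimethyl acetal | COC(OC)N(C)C | starting material
7 | N'-[(6-bromo-1-tosylindol-3-yl)methyl]-N-[(dimethylamino)methylidene]-6-bromo-1-tosylindole-3-carboximidamide | CN(C)C=NC(=NCc1cn(S(=O)(=O)c2ccc(C)cc2)c2cc(Br)ccc12)c1cn(S(=O)(=O)c2ccc(C)cc2)c2cc(Br)ccc12 | intermediate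
8 | potassium salt of 7 deprotonated at the indolylmethyl carbon (2,4-diazapentadienide) | CN(C)C=NC(=N[CH-]c1cn(S(=O)(=O)c2ccc(C)cc2)c2cc(Br)ccc12)c1cn(S(=O)(=O)c2ccc(C)cc2)c2cc(Br)ccc12.[K+] | intermediate (not isolated)
9 | potassium 2,4-bis(6-bromo-1-tosylindol-3-yl)-5-(dimethylamino)-4,5-dihydroimidazol-1-ide, racemic, relative configuration at C4/C5 not fixed and lost in the next event | CN(C)C1[N-]C(c2cn(S(=O)(=O)c3ccc(C)cc3)c3cc(Br)ccc23)=NC1c1cn(S(=O)(=O)c2ccc(C)cc2)c2cc(Br)ccc12.[K+] | intermediate (not isolated)
10 | 2,4-bis(6-bromo-1-tosylindol-3-yl)-4H-imidazole | C1=NC(c2cn(S(=O)(=O)c3ccc(C)cc3)c3cc(Br)ccc23)=NC1c1cn(S(=O)(=O)c2ccc(C)cc2)c2cc(Br)ccc12 | intermediate (not isolated)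
11 | potassium 2,4-bis(6-bromo-1-tosylindol-3-yl)imidazol-1-ide | [K+].Cc1ccc(cc1)S(=O)(=O)n1cc(-c2c[n-]c(-c3cn(S(=O)(=O)c4ccc(C)cc4)c4cc(Br)ccc34)n2)c2ccc(Br)cc21 | intermediate (not isolated)
12 | 2,4-bis(6-bromo-1-tosylindol-3-yl)-1H-imidazole | Cc1ccc(cc1)S(=O)(=O)n1cc(-c2c[nH]c(-c3cn(S(=O)(=O)c4ccc(C)cc4)c4cc(Br)ccc34)n2)c2ccc(Br)cc21 | intermediate
13 | nortopsentin A, 2,4-bis(6-bromo-1H-indol-3-yl)-1H-imidazole | Brc1ccc2c(-c3c[nH]c(-c4c[nH]c5cc(Br)ccc45)n3)c[nH]c2c1 | target

**Count and risks**

Total step count: 6. Longest linear sequence: 6 steps (1 → 2 → 3 → 5 → 7 → 12 → 13); compound 2 enters twice, in steps 2 and 3.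

Steps most likely to fail:

1. Step 5 (the new method). The silazide may fail to reach the methylene proton, or metalation may drift to indole C2. The anion may stay in an extended shape, undergo a 1,3-proton shift and be cleaved hydrolytically on work-up instead of closing. The aminal stage may also be slow to expel dimethylamide. The fallback uses known chemistry and forms N1–C5 and N3–C4 instead of C4–C5; it sets out from 2. One portion of 2 is converted with NH4Cl/AlMe3 (toluene, 80 °C) into 6-bromo-1-tosylindole-3-carboximidamide F1. A second portion is treated with MeMgBr (THF, then aq. HCl) to give 1-(6-bromo-1-tosylindol-3-yl)ethan-1-one F2, which is brominated with PhNMe3Br3 in THF to 2-bromo-1-(6-bromo-1-tosylindol-3-yl)ethan-1-one F3. Condensation of F1 with F3 (KHCO3, THF/H2O, reflux; the amidine–α-haloketone imidazole synthesis) should give 12, where the route is rejoined.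

2. Step 3. The aluminium amide may take a sulfonyl group from an indole nitrogen, or add only sluggishly to the electron-rich nitrile. The fallback activates the nitrile with acid and brings the amine in afterwards (Pinner reaction); it sets out from 2. HCl gas in MeOH/CH2Cl2 at 0 °C should give methyl 6-bromo-1-tosylindole-3-carboximidate hydrochloride F4. Stirring F4 with the free amine 3 in MeOH at rt, then an aq. NaHCO3 wash, should give amidine 5, where the route is rejoined.

3. Step 2. The amine may be released incompletely from boron, and forcing the reduction risks hydroboration of the sulfonylindole C2–C3 bond or loss of bromine. The fallback passes through the aldehyde oxidation level; it sets out from 2. iBu2AlH (CH2Cl2, −78 °C; aq. HCl) should give 6-bromo-1-tosylindole-3-carbaldehyde F5. NH2OH·HCl/NaOAc in EtOH converts it into 6-bromo-1-tosylindole-3-carbaldehyde oxime F6, and Zn in AcOH reduces the oxime to amine 3, where the route is rejoined.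

Further compounds
F1 | step 5 | 6-bromo-1-tosylindole-3-carboximidamide | NC(=N)c1cn(S(=O)(=O)c2ccc(C)cc2)c2cc(Br)ccc12
F2 | step 5 | 1-(6-bromo-1-tosylindol-3-yl)ethan-1-one | CC(=O)c1cn(S(=O)(=O)c2ccc(C)cc2)c2cc(Br)ccc12
F3 | step 5 | 2-bromo-1-(6-bromo-1-tosylindol-3-yl)ethan-1-one | BrCC(=O)c1cn(S(=O)(=O)c2ccc(C)cc2)c2cc(Br)ccc12
F4 | step 3 | methyl 6-bromo-1-tosylindole-3-carboximidate hydrochloride | Cl.COC(=N)c1cn(S(=O)(=O)c2ccc(C)cc2)c2cc(Br)ccc12
F5 | step 2 | 6-bromo-1-tosylindole-3-carbaldehyde | O=Cc1cn(S(=O)(=O)c2ccc(C)cc2)c2cc(Br)ccc12
F6 | step 2 | 6-bromo-1-tosylindole-3-carbaldehyde oxime (E shown, either isomer serves) | O/N=C/c1cn(S(=O)(=O)c2ccc(C)cc2)c2cc(Br)ccc12
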